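**Retrosynthetic overview**
- The C4–O bond is made last: water adds to an ortho-quinone methide (C4=C4a–C5=O) released from the cis-4,5,4'-triacetate, and the C2 aryl group steers the new hydroxyl trans.
- The cis-flavan-4-ol comes from the racemic 5-hydroxy-8-prenylflavanone by asymmetric transfer hydrogenation run as a kinetic resolution, which reduces the ketone and selects 2S in one operation.
- The 8-prenyl-5-hydroxyflavanone comes from the 5-O-prenylflavanone by a Claisen–Cope shift of the prenyl group from O5 to C8; before that the O-prenyl group masks one phenol so that ring C can close in one sense only.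
- Ring C is closed at O1–C2 by oxa-Michael addition in a 2'-hydroxychalcone, itself made by aldol condensation of mono-O-prenylated 2',6'-dihydroxy-4'-methoxyacetophenone with 4-silyloxybenzaldehyde.
- Ring order: rings A and B are bought; ring C is the only ring made, before the prenyl shift and before both stereocentres are fixed.

Assumption: the SMILES is read as the (2S,4R)-isomer, i.e. the 2,4-trans flavan-4-ol; the acetophenone, prenyl bromide and the silyloxybenzaldehyde are taken as catalogue compounds.

**Step 1**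
Reactants: 1 1-(2,6-dihydroxy-4-methoxyphenyl)ethanone; 2 1-bromo-3-methylbut-2-ene (prenyl bromide)
Product: 3 1-[2-hydroxy-4-methoxy-6-(3-methylbut-2-enyloxy)phenyl]ethanone
Conditions: K2CO3 (1.5 equiv), acetone, 56 °C, 6 h
Reagents that add atoms: none
Why: Williamson O-alkylation of one of two equivalent phenols; after the first alkylation the remaining phenol is locked in a hydrogen bond to the acetyl group, so the reaction stops at the mono-ether, and K2CO3 in acetone favours O- over C-alkylation.

**Step 2**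
Reactants: 3 1-[2-hydroxy-4-methoxy-6-(3-methylbut-2-enyloxy)phenyl]ethanone; 4 4-(tert-butyldimethylsilyloxy)benzaldehyde
Product: 6 (E)-1-[2-hydroxy-4-methoxy-6-(3-methylbut-2-enyloxy)phenyl]-3-[4-(tert-butyldimethylsilyloxy)phenyl]prop-2-en-1-one, via aldol adduct 5 (not isolated)
Conditions: LiN(SiMe3)2 (3.2 equiv), THF, −78 → 20 °C, 16 h
Reagents that add atoms: none
Why: Claisen–Schmidt (aldol) condensation of the lithium phenoxide-enolate of 3 with the non-enolisable aldehyde 4, followed by E1cB loss of hydroxide from aldolate 5 to give the conjugated E-chalcone; an amide base instead of hydroxide keeps the aryl silyl ether intact.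

**Step 3**
Reactants: 6 (E)-1-[2-hydroxy-4-methoxy-6-(3-methylbut-2-enyloxy)phenyl]-3-[4-(tert-butyldimethylsilyloxy)phenyl]prop-2-en-1-one
Product: 7 rac-2-[4-(tert-butyldimethylsilyloxy)phenyl]-7-methoxy-5-(3-methylbut-2-enyloxy)chroman-4-one
Conditions: DBU (0.2 equiv), MeCN, 40 °C
Reagents that add atoms: none
Why: base-catalysed 6-endo intramolecular oxa-Michael addition (chalcone–flavanone isomerisation) forms the O1–C2 bond; only one phenol is free, so ring C closes in a single sense, the doubly ortho-substituted aryl ketone favours the closed form, and C2 is formed racemic.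

**Step 4**
Reactants: 7 rac-2-[4-(tert-butyldimethylsilyloxy)phenyl]-7-methoxy-5-(3-methylbut-2-enyloxy)chroman-4-one
Product: 10 rac-2-[4-(tert-butyldimethylsilyloxy)phenyl]-5-hydroxy-7-methoxy-8-(3-methylbut-2-enyl)chroman-4-one, via ortho-dienone 8 (not isolated), via para-dienone 9 (not isolated)
Conditions: Eu(fod)3 (10 mol%), CHCl3, 60 °C, 20 h
Reagents that add atoms: none
Why: Lewis-acid-catalysed domino aromatic Claisen–Cope rearrangement, in which trivalent europium chelates the C4 carbonyl and the O5 ether oxygen and triggers the [3,3] shift to C6 (8); a Cope shift then carries the allyl unit to C8 (9) and tautomerisation gives phenol 10, so the prenyl group arrives unrearranged para to the oxygen it left (known for 5-O-prenylflavanones).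

**Step 5**
Reactants: 10 rac-2-[4-(tert-butyldimethylsilyloxy)phenyl]-5-hydroxy-7-methoxy-8-(3-methylbut-2-enyl)chroman-4-one
Product: 11 (2S,4S)-2-[4-(tert-butyldimethylsilyloxy)phenyl]-7-methoxy-8-(3-methylbut-2-enyl)chromane-4,5-diol
Conditions: RuCl[(S,S)-TsDPEN](p-cymene) (2 mol%), HCO2H/Et3N (1:1), MeCN, 30 °C, stopped at 45–48% conversion
Reagents that add atoms: none
Why: Noyori–Ikariya asymmetric transfer hydrogenation run as a kinetic resolution; the (S,S)-catalyst delivers hydride to give the 4S carbinol, which coincides with the substrate-preferred axial attack (2,4-cis product) only for (2S)-10, so (2S,4S)-11 is formed (at most 50%) while (2R)-10 stays as ketone and is removed by chromatography; this step fixes C2 as S, and the near-neutral formate medium spares the acid-labile flavan-4-ol and avoids ring opening of the flavanone.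

**Step 6**
Reactants: 11 (2S,4S)-2-[4-(tert-butyldimethylsilyloxy)phenyl]-7-methoxy-8-(3-methylbut-2-enyl)chromane-4,5-diol
Product: 13 (2S,4S)-4-acetoxy-2-(4-acetoxyphenyl)-7-methoxy-8-(3-methylbut-2-enyl)chroman-5-yl acetate, via desilylated cis-triol 12 (not isolated)
Conditions: Bu4NF (1.1 equiv), THF, 0 °C, 15 min; then pyridine, Ac2O (6 equiv), DMAP (0.1 equiv), 0 → 20 °C, 2 h
Reagents that add atoms: acetic anhydride CC(=O)OC(C)=O
Why: fluoride desilylation followed in the same flask by exhaustive DMAP-catalysed acetylation (phenoxides first, then the C4 alcohol); the medium stays basic throughout, which protects the flavan-4-ol, and no stereocentre is touched.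

**Step 7**
Reactants: 13 (2S,4S)-4-acetoxy-2-(4-acetoxyphenyl)-7-methoxy-8-(3-methylbut-2-enyl)chroman-5-yl acetate
Product: 16 (2S,4R)-2-(4-hydroxyphenyl)-7-methoxy-8-(3-methylbut-2-enyl)chromane-4,5-diol, via 4-acetoxy diphenol 14 (not isolated), via ortho-quinone methide 15 (not isolated)
Conditions: LiOH (4 equiv), THF/H2O (2:1), 0.01 M, 0 °C, 20 min; then pH 7 phosphate buffer
Reagents that add atoms: water O
Why: Proposed new method: stereoconvergent deacetylative hydration through an ortho-quinone methide – hydroxide cleaves the two aryl acetates within minutes, the 5-phenoxide of 14 expels the C4 acetate (E1cB-type 1,4-elimination) to give 15 with a planar C4, and water adds to C4 along the axial trajectory of the half-chair that keeps the C2 aryl group equatorial (chair-like transition state, the other face needs a twist-boat), which places the new C4–O bond trans to the aryl group and sets C4 as R whatever the C4 configuration of 13 was; the closest known reaction types are base-triggered generation of ortho-quinone methides from ortho-hydroxybenzyl acetates or flavan 4-thioethers with capture by nucleophiles, and the 2,4-trans-selective capture of flavan-4-yl cations by carbon nucleophiles in 4-arylflavan synthesis, but capture by water with this 1,3-induction on a 3-deoxyflavan has not been shown.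

**Compound list**
1 | 1-(2,6-dihydroxy-4-methoxyphenyl)ethanone | CC(=O)c1c(O)cc(OC)cc1O | starting material
2 | 1-bromo-3-methylbut-2-ene (prenyl bromide) | CC(C)=CCBr | starting material
3 | 1-[2-hydroxy-4-methoxy-6-(3-methylbut-2-enyloxy)phenyl]ethanone | CC(=O)c1c(O)cc(OC)cc1OCC=C(C)C | intermediate
4 | 4-(tert-butyldimethylsilyloxy)benzaldehyde | O=Cc1ccc(O[Si](C)(C)C(C)(C)C)cc1 | starting material
5 | rac-3-hydroxy-1-[2-hydroxy-4-methoxy-6-(3-methylbut-2-enyloxy)phenyl]-3-[4-(tert-butyldimethylsilyloxy)phenyl]propan-1-one (aldol adduct, not isolated) | COc1cc(O)c(C(=O)CC(O)c2ccc(O[Si](C)(C)C(C)(C)C)cc2)c(OCC=C(C)C)c1 | intermediate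
6 | (E)-1-[2-hydroxy-4-methoxy-6-(3-methylbut-2-enyloxy)phenyl]-3-[4-(tert-butyldimethylsilyloxy)phenyl]prop-2-en-1-one | COc1cc(O)c(C(=O)/C=C/c2ccc(O[Si](C)(C)C(C)(C)C)cc2)c(OCC=C(C)C)c1 | intermediate
7 | rac-2-[4-(tert-butyldimethylsilyloxy)phenyl]-7-methoxy-5-(3-methylbut-2-enyloxy)chroman-4-one | COc1cc(OCC=C(C)C)c2c(c1)OC(c1ccc(O[Si](C)(C)C(C)(C)C)cc1)CC2=O | intermediate
8 | 2-[4-(tert-butyldimethylsilyloxy)phenyl]-7-methoxy-6-(2-methylbut-3-en-2-yl)-2,3-dihydro-4H-chromene-4,5(6H)-dione (ortho-dienone, racemic diastereomer mixture, not isolated) | COC1=CC2=C(C(=O)CC(c3ccc(O[Si](C)(C)C(C)(C)C)cc3)O2)C(=O)C1C(C)(C)C=C | intermediate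
9 | 2-[4-(tert-butyldimethylsilyloxy)phenyl]-7-methoxy-8-(3-methylbut-2-enyl)-2,3-dihydro-4H-chromene-4,5(8H)-dione (para-dienone, racemic diastereomer mixture, not isolated) | COC1=CC(=O)C2=C(OC(c3ccc(O[Si](C)(C)C(C)(C)C)cc3)CC2=O)C1CC=C(C)C | intermediate
10 | rac-2-[4-(tert-butyldimethylsilyloxy)phenyl]-5-hydroxy-7-methoxy-8-(3-methylbut-2-enyl)chroman-4-one | COc1cc(O)c2c(c1CC=C(C)C)OC(c1ccc(O[Si](C)(C)C(C)(C)C)cc1)CC2=O | intermediate
11 | (2S,4S)-2-[4-(tert-butyldimethylsilyloxy)phenyl]-7-methoxy-8-(3-methylbut-2-enyl)chromane-4,5-diol (2,4-cis) | COc1cc(O)c2c(c1CC=C(C)C)O[C@H](c1ccc(O[Si](C)(C)C(C)(C)C)cc1)C[C@@H]2O | intermediate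
12 | (2S,4S)-2-(4-hydroxyphenyl)-7-methoxy-8-(3-methylbut-2-enyl)chromane-4,5-diol (2,4-cis, C4 epimer of the target, not isolated) | COc1cc(O)c2c(c1CC=C(C)C)O[C@H](c1ccc(O)cc1)C[C@@H]2O | intermediate
13 | (2S,4S)-4-acetoxy-2-(4-acetoxyphenyl)-7-methoxy-8-(3-methylbut-2-enyl)chroman-5-yl acetate | COc1cc(OC(C)=O)c2c(c1CC=C(C)C)O[C@H](c1ccc(OC(C)=O)cc1)C[C@@H]2OC(C)=O | intermediate
14 | (2S,4S)-5-hydroxy-2-(4-hydroxyphenyl)-7-methoxy-8-(3-methylbut-2-enyl)chroman-4-yl acetate (not isolated) | COc1cc(O)c2c(c1CC=C(C)C)O[C@H](c1ccc(O)cc1)C[C@@H]2OC(C)=O | intermediate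
15 | (2S)-2-(4-hydroxyphenyl)-7-methoxy-8-(3-methylbut-2-enyl)-2,3-dihydro-5H-chromen-5-one (ortho-quinone methide, not isolated) | COC1=CC(=O)C2=CC[C@@H](c3ccc(O)cc3)OC2=C1CC=C(C)C | intermediate
16 | (2S,4R)-2-(4-hydroxyphenyl)-7-methoxy-8-(3-methylbut-2-enyl)chromane-4,5-diol (2,4-trans) | COc1cc(O)c2c(c1CC=C(C)C)O[C@H](c1ccc(O)cc1)C[C@H]2O | target

**Step count**
Total steps: 7. Longest linear sequence: 7 steps (1 to 16).

**Steps most likely to fail**

Step 7 (the proposed new step). The facial selectivity of water capture may be modest. Direct saponification of the C4 acetate would give some cis-triol 12 with retention. Phenoxides may add to 15 and give dimers. Tautomerisation of 15 to the flav-3-ene is limited to slow intermolecular deprotonation, because ring C holds the C3 methylene anti to the carbonyl oxygen and so blocks an internal 1,5-hydrogen shift. The reaction must stay cold and short so that the B-ring phenoxide does not open ring C at C2.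
Fallback with known chemistry, setting out from 11 and coming back at 16: the 5-hydroxyl of 11 is silylated (TBSCl, imidazole, DMF, 0 °C) to give the bis-silyl cis-alcohol F1. Mitsunobu inversion (PPh3, DIAD, 4-nitrobenzoic acid, THF, 0 °C) gives the trans 4-nitrobenzoate F2. iBu2AlH (CH2Cl2, −78 °C) removes the ester while both phenols stay masked and gives the bis-silyl trans-alcohol F3. Bu4NF buffered with AcOH (THF, 0 °C) then gives 16.

Step 4. The ortho-dienone 8 may tautomerise before the Cope shift and give the 6-(1,1-dimethylallyl) isomer, or the shift may stall.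
Fallback, setting out from 1 and coming back at 10: 1 is C-prenylated directly with 2 (10% aq. KOH, 0 °C) to give the 3-prenyl acetophenone F4. Condensation with 4 (LiN(SiMe3)2, THF) gives the dihydroxychalcone F5. DBU-catalysed closure, in which either phenol can add, gives 10 together with its 6-prenyl regioisomer F6, and 10 is separated by chromatography.

Step 5. The chelated 5-hydroxy ketone may be reduced slowly or with a low selectivity factor, which would erode the ee of 11. The unreacted (2R)-10 cannot be recycled, because base racemisation opens ring C and would scramble the prenyl position.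
Fallback, setting out from 7 and coming back at 11: the resolution is moved to the non-chelated ketone. 7 is treated under the same transfer-hydrogenation conditions with the enantiomeric catalyst RuCl[(R,R)-TsDPEN](p-cymene), which leaves the (2S)-flavanone F7 untouched while the 2R half is reduced to the cis-alcohol F8 and discarded. F7 is taken through the Eu(fod)3 Claisen–Cope step to the (2S)-5-hydroxy-8-prenylflavanone F9. NaBH4 (THF/MeOH, −20 °C) then reduces F9 under substrate control (axial hydride delivery) to 11.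

**Further compounds**
F1 | step 7 | (2S,4S)-5-(tert-butyldimethylsilyloxy)-2-[4-(tert-butyldimethylsilyloxy)phenyl]-7-methoxy-8-(3-methylbut-2-enyl)chroman-4-ol | COc1cc(O[Si](C)(C)C(C)(C)C)c2c(c1CC=C(C)C)O[C@H](c1ccc(O[Si](C)(C)C(C)(C)C)cc1)C[C@@H]2O
F2 | step 7 | (2S,4R)-5-(tert-butyldimethylsilyloxy)-2-[4-(tert-butyldimethylsilyloxy)phenyl]-7-methoxy-8-(3-methylbut-2-enyl)chroman-4-yl 4-nitrobenzoate | COc1cc(O[Si](C)(C)C(C)(C)C)c2c(c1CC=C(C)C)O[C@H](c1ccc(O[Si](C)(C)C(C)(C)C)cc1)C[C@H]2OC(=O)c1ccc(cc1)[N+](=O)[O-]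
F3 | step 7 | (2S,4R)-5-(tert-butyldimethylsilyloxy)-2-[4-(tert-butyldimethylsilyloxy)phenyl]-7-methoxy-8-(3-methylbut-2-enyl)chroman-4-ol | COc1cc(O[Si](C)(C)C(C)(C)C)c2c(c1CC=C(C)C)O[C@H](c1ccc(O[Si](C)(C)C(C)(C)C)cc1)C[C@H]2O
F4 | step 4 | 1-[2,6-dihydroxy-4-methoxy-3-(3-methylbut-2-enyl)phenyl]ethanone | CC(=O)c1c(O)cc(OC)c(CC=C(C)C)c1O
F5 | step 4 | (E)-1-[2,6-dihydroxy-4-methoxy-3-(3-methylbut-2-enyl)phenyl]-3-[4-(tert-butyldimethylsilyloxy)phenyl]prop-2-en-1-one | COc1cc(O)c(C(=O)/C=C/c2ccc(O[Si](C)(C)C(C)(C)C)cc2)c(O)c1CC=C(C)C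
F6 | step 4 | rac-2-[4-(tert-butyldimethylsilyloxy)phenyl]-5-hydroxy-7-methoxy-6-(3-methylbut-2-enyl)chroman-4-one | COc1cc2c(c(O)c1CC=C(C)C)C(=O)CC(c1ccc(O[Si](C)(C)C(C)(C)C)cc1)O2
F7 | step 5 | (2S)-2-[4-(tert-butyldimethylsilyloxy)phenyl]-7-methoxy-5-(3-methylbut-2-enyloxy)chroman-4-one | COc1cc(OCC=C(C)C)c2c(c1)O[C@H](c1ccc(O[Si](C)(C)C(C)(C)C)cc1)CC2=O
F8 | step 5 | (2R,4R)-2-[4-(tert-butyldimethylsilyloxy)phenyl]-7-methoxy-5-(3-methylbut-2-enyloxy)chroman-4-ol | COc1cc(OCC=C(C)C)c2c(c1)O[C@@H](c1ccc(O[Si](C)(C)C(C)(C)C)cc1)C[C@H]2O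
F9 | step 5 | (2S)-2-[4-(tert-butyldimethylsilyloxy)phenyl]-5-hydroxy-7-methoxy-8-(3-methylbut-2-enyl)chroman-4-one | COc1cc(O)c2c(c1CC=C(C)C)O[C@H](c1ccc(O[Si](C)(C)C(C)(C)C)cc1)CC2=O
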